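At the end of 15 min each flask is read once, and we want to know which product holds most of the substrate, and how much.

    substrate ⇌ open intermediate (K1 = 28, k1 = 0.076 min⁻¹, Ea1 = 85.0 kJ mol⁻¹, ΔH1 = 25.0 kJ mol⁻¹)
    open intermediate → target (k2 = 0.028 min⁻¹, Ea2 = 94.0 kJ mol⁻¹)
    substrate → side product A (k3 = 0.28 min⁻¹, Ea3 = 86.0 kJ mol⁻¹)
    open intermediate → side product B (k4 = 0.13 min⁻¹, Ea4 = 80.0 kJ mol⁻¹)
    substrate → side product B (k5 = 0.020 min⁻¹, Ea5 = 83.0 kJ mol⁻¹)
    capture agent + open intermediate → trapped intermediate (k6 = 0.39 M⁻¹ min⁻¹, Ea6 = 60.0 kJ mol⁻¹)
    substrate + open intermediate → side product C (k7 = 2.0 M⁻¹ min⁻¹, Ea7 = 40.0 kJ mol⁻¹)
    substrate + target ⇌ idle adduct, settled at all times (K8 = 31 M⁻¹, ΔH8 = −9.00 kJ mol⁻¹)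
    (constants at 5 °C)

- gamma: substrate 0.10 M; capture agent 5.00 mM; temperature 5 °C; time 15 min
- delta: substrate 0.10 M; capture agent 5.00 mM; temperature 30 °C; time 15 min

- a species is counted by the substrate in it: one side product C or idle adduct counts as two
- amounts and yields of target count idle adduct too
- at 5 °C the constants are as listed, elsewhere as the activation energies and enthalpies make them
- in an amount of target, one idle adduct counts as one target

- which of these there is most of at the end, counted by the substrate in it, gamma (side product C / side product A / side product B / target)
- which of these there is most of at the end, counted by the substrate in it, delta (side product C / side product A / side product B / target)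
- amount of the one of these that there is most of at the end, in percent of the substrate charged, gamma
- amount of the one of these that there is most of at the end, in percent of the substrate charged, delta

Substrate has first-order exits to open intermediate, side product A and side product B, together 0.376 min⁻¹ in gamma. We carry one quantity, the A share: the rate constant to side product A over the sum of those first-order constants, 74.5 %, a branching fraction. Let a be the fraction of the charge still substrate and f the fraction lost from it by the bimolecular drain to side product C. Then side product A stands at the A share times (1 − a − f), provided the way back from open intermediate can be dropped. In gamma we drop it, because its constant, 0.002714 min⁻¹, is far smaller than the exits of open intermediate to target and side product B, 0.158 min⁻¹. Capture, at 0.001950 min⁻¹, is dropped for the same reason.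

Setting f to nothing and letting a decay at 0.376 min⁻¹ gives the upper bound for gamma, 74.2 %. For a first lower bound, open intermediate cannot exceed 20.2 % of the charge, so the drain adds at most 0.0404 min⁻¹ to the loss of substrate, which gives 67.0 %.

Now we go round once more. We put the first-round a and the open intermediate it feeds back into the drain, and f comes to 3.79 %. That overshoots, since the first round ignores the drain on both partners, so the lower bound for gamma rises to 71.4 %. We commit to the middle, 72.8 %, and the winner in gamma is side product A, because the A share exceeds what remains for the others together.

In delta the constant to side product A is 6.01 min⁻¹. Per unit going to side product A, the other first-order exits take 0.262 and 0.0642. Our figure for delta is therefore 75.4 %, again for side product A.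

The forecast names side product A at 72 % for gamma and side product A at 75 % for delta, on the ground that direct substrate loss to side product A “takes about three quarters of the first-order substrate consumption at both temperatures”. Its gamma figure lies inside our bracket, below the upper bound and above the lower.

The flasks give side product A at 72.0 % in gamma and side product A at 75.0 % in delta. The gamma value sits inside the bracket, nearer its lower edge. The A share also serves gamma read early, at 4.0 min. The first-round substrate left is 22.2 %, so the upper bound is 58.0 %. The drain by then comes to 2.70 %, so the lower bound is 55.9 %. That flask holds 57.0 % of side product A, with 21.0 % still substrate.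

(The constants used here are made up; the result is computed.)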